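In the ochre run the starting material had fallen to 51.9% by 3.00 d, with the partner at 2.5 M. Read as a pseudo-first-order loss, that reading gives k′ = ln(amount charged / amount left) / time = 0.219 d⁻¹. Dividing by the partner gives the loss constant k = k′ / partner = 0.0874 L mol⁻¹ d⁻¹, so the fraction left is reckoned as exp(−k × partner × time), with the partner held at its charge. I assume that the partner sets this loss and that the second reagent does not.

- ochre: starting material 1 M; partner 2.5 M; second reagent 0.50 M; run made earlier
- flask: starting material 1.0 M; partner 2.50 M; second reagent 1.00 M; time 15 d

- ochre (time / d: target / %, side product B / %, starting material / %): 0.167: 0.2, 0.5, 95.7; 0.500: 0.4, 2.7, 87.6; 0.833: 2.2, 8.1, 81.1; 1.25: 3.3, 12.7, 74.1; 1.67: 4.0, 18.9, 68.6; 2.50: 5.8, 27.9, 58.3; 3.00: 6.2, 32.7, 51.9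

(scatter of a reading: 0.5 percentage points)

* which holds at 15 d: what has brought the reaction to rest, or that it has not come to rest (the partner has run out first / it is still moving / all of the starting material has reacted / the second reagent has run out first)
* how much target there is at 15 d, in percent of the starting material charged
* how much side product B there is at 15 d, in percent of the starting material charged
* amount of target if the flask were left three thousand times as long, in percent of the starting material charged

- the reaction counts as stopped when no species that holds the starting material changes by six tenths of a point or more over the second half of the time

Now turn the question round. For the new flask to count as stopped at 15 d, the starting material would have to fall by less than 0.600 of a point over the second half. On this first-order reckoning, that would take a k′ of about 0.682 d⁻¹, which is 3.11 times the 0.219 d⁻¹ you have. My reckoning instead leaves 19.4% at half time and 3.77% at the end. That is a fall of 16 percentage points, so I say the flask is still moving.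

The forecast also says it is still moving, with target 27%, side product B 59% and 32% of target in the long run. It differs from my reckoning on what remains: “with about 12% starting material left and still falling”.

The flask gives it is still moving, target 21.6%, side product B 61.2% and 22.6% in the long run.

    starting material + partner → intermediate (k = 1.07 × 10⁻⁶ L mol⁻¹ s⁻¹)
    second reagent + intermediate → target (k = 8.21 × 10⁻⁶ L mol⁻¹ s⁻¹)
    intermediate → side product B (k = 1.91 × 10⁻⁵ s⁻¹)
    starting material + second reagent → side product A (k = 3.76 × 10⁻⁷ L mol⁻¹ s⁻¹)

The flask and the forecast agree on the ending, but the forecast's target stands 5.4 points above the flask's. In the flask the starting material fell from 19.9% to 5.11% over the second half, a drop of 15 points, against the 16 points reckoned. Now take the neighbouring flask with 1.0 M of partner, everything else as charged. The same k, with the partner held at its charge, leaves 27.0% of its starting material. At 15.0 d that neighbour held 27% of its starting material, with 48% of its partner left.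

All runs are simulated from invented constants.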